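The earlier runs and the new flask were generated by integration with constants of no real substance.

Leave the constants unfitted: two extreme flasks and one number from the grey run carry the answer.

| flask | X | Z | G | remark | time |
|---|---|---|---|---|---|
| grey | 0.083 M | 0.074 M | 0.166 M | run made earlier |  |
| amber | 0.083 M | 0.11 M | 0.166 M | run made earlier |  |
| teal | 0.083 M | 0.14 M | 0.166 M | run made earlier |  |
| north-west | 0.083 M | 0.0664 M | 0.166 M |  | 80 min |
| south | 0.083 M | 0.166 M | 0.166 M |  | 80 min |

| run | time / min | J / % | E / % |
|---|---|---|---|
| grey | 15.0 | 55.8 | 1.3 |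
| grey | 30.0 | 53.3 | 0 |
| grey | 40.0 | 54.6 | 1.3 |
| grey | 60.0 | 53.6 | 1.2 |
| amber | 8.00 | 50.9 | 1.5 |
| amber | 20.0 | 50.8 | 2.4 |
| amber | 40.0 | 51.1 | 3.7 |
| amber | 60.0 | 50.9 | 3.4 |
| teal | 8.00 | 34.6 | 6.5 |
| teal | 20.0 | 37.2 | 8.9 |
| teal | 40.0 | 35.4 | 8.4 |
| teal | 60.0 | 36.0 | 6.3 |

(scatter of a reading: 1 percentage point)

* which of these holds the largest part of the X at the end of north-west (Q / X / E / J)
* which of these holds the largest part of the X at the end of south (Q / X / E / J)
* amount of J at the end of north-west, in percent of the X charged

- the numbers in the tables scatter by 1 percentage point (one standard deviation)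

**Uptake first.** The grey readings of J stay flat within the scatter, so assume the exchange has stopped with the Z bound. Uptake per X is then u = cZ/cX as charged: 0.892 in grey, 0.800 in north-west, 2.00 in south.

**Chance end.** Let 3 like sites share the uptake by chance (the statistical distribution). A site stays empty with probability w = 1 − u/3, so X is w cubed and J is u times w squared. North-west then holds X at 39.4% and J at 43.0%, J ahead. South holds Q at 44.4% and E at 29.6%, Q ahead.

**Turn-taking end.** Now let each Z go to the least exchanged form. North-west gets J at 80.0% and X at 20.0%, and south gets Q at 100 per cent. Both ends name the same leader in each flask.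

**Between them.** Grey J reads 54.3% on average, above its chance value of 44.0% and below its turn-taking value of 89.2%. Call the fraction of that span covered the ordering s, here 0.228. Assume s holds for the nearby charge of north-west, and J there comes to 51.5%.

**The forecast.** It names J for north-west and Q for south and gives J in north-west at 51.5%, range 48% to 55%, with “J peaks near 54%” among its grounds. This reckoning differs from it by 0.047 percentage points.

**The result.** North-west ends with J at 53.1%, ahead of X at 32.6%, and south ends with Q at 64.4%.

    X + Z → G + J (k = 1.60 /M/s)
    Q + Z → G + E (k = 0.120 /M/s)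
    J + Z → G + Q (k = 0.570 /M/s)
    X → L (k = 6.30 × 10⁻⁶ /s)

**One more flask.** In north-west Z, the limiting reagent, stands at 0% of its charge, the uptake is 0.800 equiv, and J places that flask at s = 0.273. Take the grey s to a flask like north-west but with 0.017 M of Z: u is 0.205, chance gives J 17.8%, s lifts it to 18.4%, and that flask holds J at 18.9%.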